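**Retrosynthetic overview**
- The target comes from its bis(benzyl ether) by hydrogenolysis.
- The bis(benzyl ether) comes from an all-cis γ-aryl lactone by a fluoride-triggered ring switch (translactonisation): ring B (the target lactone, closed on the C9′ oxygen) is formed last, from ring A (lactone closed on the C7 oxygen).
- The all-cis lactone comes from a cis α-methylidene γ-aryl lactone by rhodium-catalysed conjugate arylation and face-selective protonation, which sets C8.
- Key C7–C8′ bond: ring A (formed first) comes from O-benzylvanillin and a 2-(methoxycarbonyl)allylchromium made from a (Z)-2-(bromomethyl)but-2-enoate. The enoate β-carbon acts as the nucleophile (ester β-anion, homoenolate-type reagent) towards the aldehyde carbon; the addition is syn-selective and catalyst-controlled and sets C7 and C8′.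
- The allylic bromide comes from the Morita–Baylis–Hillman adduct of methyl acrylate and (tert-butyldimethylsilyloxy)acetaldehyde.

Assumption: the target is taken exactly as the SMILES, i.e. the (3R,4R)-lactone with an (R)-carbinol (7R,8R,8′R in lignan numbering: C7 carbinol carbon, C8′ lactone β-carbon, C8 lactone α-carbon, C9′ lactone OCH2).

**Route**

Step 1
Reactants: 1 methyl acrylate; 2 (tert-butyldimethylsilyloxy)acetaldehyde
Product: 3 methyl 4-[(tert-butyldimethylsilyl)oxy]-3-hydroxy-2-methylidenebutanoate (racemic)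
Conditions: DABCO (0.5 equiv), 1 (3 equiv), 1,4-dioxane/H2O 1:1, rt, 48 h
Reagents that add atoms: none
Why: Morita–Baylis–Hillman reaction: DABCO adds to the acrylate, the ammonium enolate attacks the unhindered α-silyloxy aldehyde and the amine is eliminated; the carbinol centre is racemic and is erased in step 2.

Step 2
Reactants: 3
Product: 5 methyl (2Z)-2-(bromomethyl)-4-[(tert-butyldimethylsilyl)oxy]but-2-enoate, via alkoxysulfonium bromide 4 (not isolated)
Conditions: NBS (1.2 equiv), Me2S (1.3 equiv), CH2Cl2, 0 °C to rt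
Reagents that add atoms: N-bromosuccinimide, O=C1CCC(=O)N1Br
Why: Corey–Kim-type activation turns the hydroxyl into an alkoxysulfonium leaving group and bromide attacks the terminal methylene in an SN2′ sense, giving the conjugated allylic bromide with CH2OTBS trans to the ester (2Z, the thermodynamically preferred geometry) under neutral conditions that spare the silyl ether.

Step 3
Reactants: 5; 6 4-(benzyloxy)-3-methoxybenzaldehyde (O-benzylvanillin)
Product: 9 (4R,5R)-5-[4-(benzyloxy)-3-methoxyphenyl]-4-{[(tert-butyldimethylsilyl)oxy]methyl}-3-methylidenedihydrofuran-2(3H)-one, via trimethylsilyl ether 7 (not isolated), via hydroxy ester 8 (not isolated)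
Conditions: CrCl2 (10 mol %), C2-symmetric 3,6-diphenyl-1,8-bis(4-isopropyl-4,5-dihydro-1,3-oxazol-2-yl)-9H-carbazole (12 mol %, one antipode), Mn powder (2 equiv), TMSCl (2 equiv), iPr2NEt (0.3 equiv), THF, 0 °C to rt; 1 M aq HCl/THF, 0 °C, 15 min; then PPTS (0.2 equiv), toluene, 60 °C
Reagents that add atoms: none
Why: Proposed new method: divalent chromium (regenerated by Mn, with TMSCl freeing the alkoxide) inserts into the C–Br bond of 5 to give a trivalent 2-(methoxycarbonyl)allylchromium that is nucleophilic at the enoate β-carbon, i.e. an ester β-anion (homoenolate-type) equivalent, and this carbon attacks the aldehyde carbon of 6 through a closed chair transition state with the aryl group equatorial and the CH2OTBS group axial (it stays cis to the CH2Cr carbon to avoid the ester), so the new C–C bond forms syn and the chromium-bound tridentate ligand selects the Re face of the aldehyde, setting both stereocentres as (3R,4R) in 7; dilute acid removes the O–TMS group and PPTS closes the cis γ-lactone; closest known reaction types are the catalytic asymmetric Nozaki–Hiyama–Kishi 2-(alkoxycarbonyl)allylation of aldehydes and the cis-selective chromium-mediated lactone synthesis from (Z)-2-(bromomethyl)alk-2-enoates; the ligand antipode is the one that gives Re-face attack (a test run shows the sense).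

Step 4
Reactants: 9; 10 [4-(benzyloxy)-3-methoxyphenyl]boronic acid
Product: 11 (3R,4R,5R)-3-[4-(benzyloxy)-3-methoxybenzyl]-5-[4-(benzyloxy)-3-methoxyphenyl]-4-{[(tert-butyldimethylsilyl)oxy]methyl}dihydrofuran-2(3H)-one (all-cis)
Conditions: [Rh(OH)(cod)]2 (3 mol %), 10 (2 equiv), 1,4-dioxane/H2O 10:1, 40 °C
Reagents that add atoms: none
Why: Hayashi–Miyaura rhodium-catalysed 1,4-addition: the aryl group passes from boron to monovalent rhodium and adds to the exocyclic methylene carbon, and the rhodium enolate is protonated by water at C3 from the ring face opposite the cis C4 and C5 substituents under neutral conditions that do not epimerise, which sets C3 as R and gives the all-cis lactone.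

Step 5
Reactants: 11
Product: 13 (3R,4R)-3-[4-(benzyloxy)-3-methoxybenzyl]-4-{(R)-[4-(benzyloxy)-3-methoxyphenyl](hydroxy)methyl}dihydrofuran-2(3H)-one, via hydroxymethyl lactone 12 (not isolated)
Conditions: Bu4NF (TBAF, 1.2 equiv), THF, 0 °C, 1 h; AcOH quench
Reagents that add atoms: none
Why: Fluoride cleaves the primary silyl ether and the freed C4 CH2O oxygen attacks the lactone carbonyl (intramolecular transesterification, translactonisation), expelling the C5 benzylic oxygen; relief of the all-cis strain drives the ring switch to the trans-3,4-disubstituted lactone, and since no bond to a stereocentre is broken the (3R,4R,5R) centres become the (3R,4R) ring carbons and the (R)-carbinol.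

Step 6
Reactants: 13
Product: 14 (3R,4R)-4-[(R)-hydroxy(4-hydroxy-3-methoxyphenyl)methyl]-3-(4-hydroxy-3-methoxybenzyl)dihydrofuran-2(3H)-one (the target)
Conditions: H2 (1 atm), Pd/C (10 wt %, 5 mol % Pd), EtOAc, rt, stopped at full conversion (about 1–2 h)
Reagents that add atoms: none
Why: Catalytic hydrogenolysis of the two aryl benzyl ethers is far faster than C–O hydrogenolysis of the secondary benzylic alcohol under neutral conditions at 1 atm, so stopping at two equivalents of H2 leaves all three stereocentres and the lactone untouched.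

**Compound list**
1 | methyl acrylate | C=CC(=O)OC | starting material
2 | (tert-butyldimethylsilyloxy)acetaldehyde | O=CCO[Si](C)(C)C(C)(C)C | starting material
3 | methyl 4-[(tert-butyldimethylsilyl)oxy]-3-hydroxy-2-methylidenebutanoate (racemic) | C=C(C(=O)OC)C(O)CO[Si](C)(C)C(C)(C)C | intermediate
4 | {[1-[(tert-butyldimethylsilyl)oxy]-3-(methoxycarbonyl)but-3-en-2-yl]oxy}dimethylsulfonium bromide (racemic, formed in the flask, not isolated) | C=C(C(=O)OC)C(O[S+](C)C)CO[Si](C)(C)C(C)(C)C.[Br-] | intermediate
5 | methyl (2Z)-2-(bromomethyl)-4-[(tert-butyldimethylsilyl)oxy]but-2-enoate | COC(=O)/C(CBr)=C/CO[Si](C)(C)C(C)(C)C | intermediate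
6 | 4-(benzyloxy)-3-methoxybenzaldehyde | COc1cc(C=O)ccc1OCc1ccccc1 | starting material
7 | methyl (3R,4R)-4-[4-(benzyloxy)-3-methoxyphenyl]-3-{[(tert-butyldimethylsilyl)oxy]methyl}-2-methylidene-4-[(trimethylsilyl)oxy]butanoate (formed in the flask, not isolated) | COC(=O)C(=C)[C@H](CO[Si](C)(C)C(C)(C)C)[C@@H](O[Si](C)(C)C)c1ccc(OCc2ccccc2)c(OC)c1 | intermediate
8 | methyl (3R,4R)-4-[4-(benzyloxy)-3-methoxyphenyl]-3-{[(tert-butyldimethylsilyl)oxy]methyl}-4-hydroxy-2-methylidenebutanoate (formed in the flask, not isolated) | COC(=O)C(=C)[C@H](CO[Si](C)(C)C(C)(C)C)[C@@H](O)c1ccc(OCc2ccccc2)c(OC)c1 | intermediate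
9 | (4R,5R)-5-[4-(benzyloxy)-3-methoxyphenyl]-4-{[(tert-butyldimethylsilyl)oxy]methyl}-3-methylidenedihydrofuran-2(3H)-one (4,5-cis) | C=C1C(=O)O[C@@H](c2ccc(OCc3ccccc3)c(OC)c2)[C@H]1CO[Si](C)(C)C(C)(C)C | intermediate
10 | [4-(benzyloxy)-3-methoxyphenyl]boronic acid | COc1cc(B(O)O)ccc1OCc1ccccc1 | starting material
11 | (3R,4R,5R)-3-[4-(benzyloxy)-3-methoxybenzyl]-5-[4-(benzyloxy)-3-methoxyphenyl]-4-{[(tert-butyldimethylsilyl)oxy]methyl}dihydrofuran-2(3H)-one (all-cis) | COc1cc(C[C@H]2C(=O)O[C@@H](c3ccc(OCc4ccccc4)c(OC)c3)[C@H]2CO[Si](C)(C)C(C)(C)C)ccc1OCc1ccccc1 | intermediate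
12 | (3R,4R,5R)-3-[4-(benzyloxy)-3-methoxybenzyl]-5-[4-(benzyloxy)-3-methoxyphenyl]-4-(hydroxymethyl)dihydrofuran-2(3H)-one (formed in the flask, not isolated) | COc1cc(C[C@H]2C(=O)O[C@@H](c3ccc(OCc4ccccc4)c(OC)c3)[C@H]2CO)ccc1OCc1ccccc1 | intermediate
13 | (3R,4R)-3-[4-(benzyloxy)-3-methoxybenzyl]-4-{(R)-[4-(benzyloxy)-3-methoxyphenyl](hydroxy)methyl}dihydrofuran-2(3H)-one | COc1cc(C[C@H]2C(=O)OC[C@@H]2[C@@H](O)c2ccc(OCc3ccccc3)c(OC)c2)ccc1OCc1ccccc1 | intermediate
14 | (3R,4R)-4-[(R)-hydroxy(4-hydroxy-3-methoxyphenyl)methyl]-3-(4-hydroxy-3-methoxybenzyl)dihydrofuran-2(3H)-one | COc1cc(C[C@H]2C(=O)OC[C@@H]2[C@@H](O)c2ccc(O)c(OC)c2)ccc1O | target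

**Totals and risks**

Total step count: 6. Longest linear sequence: 6 steps (1/2 → 3 → 5 → 9 → 11 → 13 → 14).

The three steps most likely to fail:

- **Chromium coupling (step 3).** The risks are the level of enantio- and syn-selectivity with this γ-(silyloxymethyl) bromide and loss of the β-silyloxy group from the allylchromium. The fallback sets out from 3 and comes back at 9.
  - Acetylation (Ac2O, DMAP, pyridine) gives methyl 3-acetoxy-4-[(tert-butyldimethylsilyl)oxy]-2-methylidenebutanoate F1.
  - Copper-catalysed SN2′ borylation (B2pin2, CuCl, LiCl, KOAc, DMF, rt) gives the allylboronate methyl (2E)-4-[(tert-butyldimethylsilyl)oxy]-2-[(4,4,5,5-tetramethyl-1,3,2-dioxaborolan-2-yl)methyl]but-2-enoate F2, in which CH2OTBS is cis to the CH2B carbon.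
  - Allylboration of 6 catalysed by a chiral BINOL phosphoric acid (3,3′-bis(2,4,6-triisopropylphenyl)-1,1′-binaphthyl-2,2′-diyl hydrogen phosphate, antipode chosen for Re-face attack; toluene, −30 °C) is stereospecific through a chair transition state and gives the same syn adduct 8, which PPTS lactonises to 9.
  - This replaces chromium redox catalysis with a boron reagent whose geometry is fixed before the C–C bond forms.

- **Conjugate arylation (step 4).** The risk is imperfect face selectivity in the protonation, or epimerisation of the strained all-cis product, giving C3 epimers. The fallback sets out from 9 and comes back at 11.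
  - Heck arylation of 9 with 1-(benzyloxy)-4-iodo-2-methoxybenzene (Pd(OAc)2, Bu4NCl, NaHCO3, DMF, 60 °C) gives (3E,4R,5R)-3-[4-(benzyloxy)-3-methoxybenzylidene]-5-[4-(benzyloxy)-3-methoxyphenyl]-4-{[(tert-butyldimethylsilyl)oxy]methyl}dihydrofuran-2(3H)-one F3.
  - Homogeneous hydrogenation ([Ir(cod)(PCy3)(py)]PF6, H2 1 atm, CH2Cl2) adds both hydrogens to the ring face opposite the C4 and C5 substituents and gives 11.
  - C3 is then set by syn delivery of H2 from the metal and not by enolate protonation; the benzyl ethers and the benzylic lactone C–O bond survive this non-hydrogenolytic catalyst.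

- **Ring switch (step 5).** The risk is an incomplete switch (mixture of 12 and 13) or C3 epimerisation by basic fluoride. The fallback sets out from 11 and comes back at 13.
  - After desilylation with Bu4NF, aqueous LiOH (THF/H2O, 0 °C) opens whichever lactone is present to the lithium salt of (2R,3R)-2-[4-(benzyloxy)-3-methoxybenzyl]-3-{(R)-[4-(benzyloxy)-3-methoxyphenyl](hydroxy)methyl}-4-hydroxybutanoic acid F4. As a carboxylate the α-centre can no longer epimerise.
  - Careful acidification to pH 3 (or EDC·HCl in CH2Cl2) closes the γ-lactone kinetically on the unhindered primary hydroxyl, giving 13.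
  - This replaces the equilibrium acyl transfer with hydrolysis and kinetic relactonisation.

**Further compounds**
F1 | step 3 | methyl 3-acetoxy-4-[(tert-butyldimethylsilyl)oxy]-2-methylidenebutanoate (racemic) | C=C(C(=O)OC)C(OC(C)=O)CO[Si](C)(C)C(C)(C)C
F2 | step 3 | methyl (2E)-4-[(tert-butyldimethylsilyl)oxy]-2-[(4,4,5,5-tetramethyl-1,3,2-dioxaborolan-2-yl)methyl]but-2-enoate | COC(=O)/C(CB1OC(C)(C)C(C)(C)O1)=C/CO[Si](C)(C)C(C)(C)C
F3 | step 4 | (3E,4R,5R)-3-[4-(benzyloxy)-3-methoxybenzylidene]-5-[4-(benzyloxy)-3-methoxyphenyl]-4-{[(tert-butyldimethylsilyl)oxy]methyl}dihydrofuran-2(3H)-one | COc1cc(/C=C2/C(=O)O[C@@H](c3ccc(OCc4ccccc4)c(OC)c3)[C@H]2CO[Si](C)(C)C(C)(C)C)ccc1OCc1ccccc1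
F4 | step 5 | (2R,3R)-2-[4-(benzyloxy)-3-methoxybenzyl]-3-{(R)-[4-(benzyloxy)-3-methoxyphenyl](hydroxy)methyl}-4-hydroxybutanoic acid | COc1cc(C[C@@H](C(=O)O)[C@H](CO)[C@@H](O)c2ccc(OCc3ccccc3)c(OC)c2)ccc1OCc1ccccc1
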